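**Retrosynthetic overview**
1. C14–O: the target comes from an exocyclic vinyl oxirane and methacrylic acid by Pd-catalysed 1,4-addition, which moves the alkene into C5=C10 and frees the 6-OH only in the last step.
2. The vinyl oxirane comes from a trans-fused enone lactone: nucleophilic epoxidation (C6–O), Wittig methylenation (C14), prenyl end to CH2OAc, lactone α-methylenation.
3. The enone lactone comes from a monocyclic keto acetal lactone by intramolecular aldol condensation (C5=C6).
4. Key disconnection, lactone C8–O: an enone acid, made and cyclised in one tandem cross-metathesis/oxa-Michael step from a vinyl ketone and a β-vinyl acid.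
5. Vinyl ketone from (S)-citronellal (C4); acid from a Rh-catalysed asymmetric vinyl addition (C7). Ring order: γ-lactone, then cyclohexene ring, then a transient oxirane.

Assumption: atom labels C1–C14 follow the target (C5–C10 ring, C4 side-chain stereocentre, C1 the CH2O chain end, C11–C13 lactone carbons, C14 the CH2O on C10); both starting building blocks are taken as catalogue items, (S)-citronellal in enantiopure form.

**Step 1**
Reactants: 1 methyl (2E)-4,4-dimethoxybut-2-enoate
Product: 3 (3S)-3-(dimethoxymethyl)pent-4-enoic acid, via methyl ester 2 (not isolated)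
Conditions: CH2=CHBF3K (2 equiv), [Rh(cod)Cl]2 (2.5 mol%), (R)-BINAP (5.5 mol%), toluene/H2O 10:1, 90 °C; then LiOH·H2O, THF/H2O, 0 → 20 °C; cold aq. HCl to pH 4
Reagents that add atoms: potassium vinyltrifluoroborate C=C[B-](F)(F)F.[K+]; lithium hydroxide [Li+].[OH-]
Why: Hayashi–Miyaura rhodium-catalysed asymmetric 1,4-addition, in which the BINAP–vinylrhodium species adds to one face of the E enoate and sets C7 (the ligand enantiomer is chosen for the 3S sense by analogy with crotonate additions), followed by ester saponification in the same pot.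

**Step 2**
Reactants: 4 (S)-citronellal
Product: 6 (5S)-5,9-dimethyldeca-1,8-dien-3-one, via bromomagnesium alkoxide 5 (not isolated)
Conditions: CH2=CHMgBr (1.1 equiv), THF, −78 → 0 °C; then 1,1′-(azodicarbonyl)dipiperidine (1.2 equiv), 0 → 20 °C
Reagents that add atoms: vinylmagnesium bromide C=C[Mg]Br
Why: Grignard 1,2-addition followed by Mukaiyama oxidation of the bromomagnesium alkoxide (hydride transfer to the azo compound) gives the vinyl ketone in one pot without touching the C4 centre, which is β to the carbonyl.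

**Step 3**
Reactants: 6 (5S)-5,9-dimethyldeca-1,8-dien-3-one; 3 (3S)-3-(dimethoxymethyl)pent-4-enoic acid
Product: 8 (4S,5R)-4-(dimethoxymethyl)-5-[(4S)-4,8-dimethyl-2-oxonon-7-en-1-yl]oxolan-2-one, via enone acid 7 (not isolated)
Conditions: 3 (2 equiv), second-generation Hoveyda–Grubbs catalyst (5 mol%), CH2Cl2 (0.3 M), 40 °C; then DBU (20 mol%), 20 °C
Reagents that add atoms: none
Why: Proposed new method: tandem olefin cross-metathesis/intramolecular carboxylic-acid oxa-Michael lactonisation, in which the ruthenium carbene joins the two terminal alkenes to the E enone acid (ethene lost) and the DBU carboxylate ion pair then adds 5-exo-trig to the enone β-carbon and protonates the enolate; because this addition is reversible the lactone settles as the 4,5-trans isomer dictated by C7, so the step forms the C8–O bond, the lactone ring and the C8 (R) centre; the closest known chemistry is the tandem cross-metathesis/oxa-conjugate cyclisation of hydroxy alkenes with enones to tetrahydropyrans and base-mediated oxa-Michael lactonisation of keto enoic acids.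

**Step 4**
Reactants: 8 (4S,5R)-4-(dimethoxymethyl)-5-[(4S)-4,8-dimethyl-2-oxonon-7-en-1-yl]oxolan-2-one
Product: 10 (3aR,7aR)-5-[(2S)-6-methylhept-5-en-2-yl]-3a,7a-dihydro-1-benzofuran-2,6(3H,7H)-dione, via keto aldehyde 9 (not isolated)
Conditions: 1 M aq. HCl, THF, 20 °C; then Bn2NH2+ CF3CO2− (0.5 equiv), toluene, 50 °C
Reagents that add atoms: none
Why: Acetal hydrolysis followed by intramolecular aldol condensation (the ketone α-carbon C5 onto the C6 aldehyde, the only six-membered mode) closes the cyclohexenone, while C7 and C8 are carried over from the trans lactone, the more stable arrangement of the epimerisable formyl centre.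

**Step 5**
Reactants: 10 (3aR,7aR)-5-[(2S)-6-methylhept-5-en-2-yl]-3a,7a-dihydro-1-benzofuran-2,6(3H,7H)-dione
Product: 11 (3aS,4S,5S,7aR)-4,5-epoxy-5-[(2S)-6-methylhept-5-en-2-yl]hexahydro-1-benzofuran-2,6-dione
Conditions: tBuOOH (3 equiv, decane solution), BnMe3N+ OH− (Triton B, 10 mol%), THF, 0 °C
Reagents that add atoms: tert-butyl hydroperoxide CC(C)(C)OO
Why: Weitz–Scheffer nucleophilic epoxidation, in which the peroxide anion attacks the β-carbon C6 axially, anti to the axial hydrogen on the ring-fusion carbon C7 of the locked trans-fused bicycle, so the oxirane lands cis to the C7–C11 bond and trans to the lactone oxygen (C6 configuration of the target), while the electron-rich prenyl alkene is inert.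

**Step 6**
Reactants: 11 (3aS,4S,5S,7aR)-4,5-epoxy-5-[(2S)-6-methylhept-5-en-2-yl]hexahydro-1-benzofuran-2,6-dione
Product: 13 (3aS,4S,5S,7aR)-4,5-epoxy-5-[(2S)-5-hydroxypentan-2-yl]hexahydro-1-benzofuran-2,6-dione, via aldehyde 12 (not isolated)
Conditions: O3, CH2Cl2/MeOH 4:1, −78 °C; Me2S; then NaBH(OAc)3, AcOH, CH2Cl2, 20 °C
Reagents that add atoms: ozone [O-][O+]=O
Why: Ozonolysis of the only remaining C=C (the prenyl terminus) followed by chemoselective NaBH(OAc)3 reduction of the aldehyde, which leaves the hindered epoxy ketone and the lactone untouched.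

**Step 7**
Reactants: 13 (3aS,4S,5S,7aR)-4,5-epoxy-5-[(2S)-5-hydroxypentan-2-yl]hexahydro-1-benzofuran-2,6-dione
Product: 14 (3aS,4S,5R,7aR)-4,5-epoxy-5-[(2S)-5-hydroxypentan-2-yl]-6-methylidenehexahydro-1-benzofuran-2(3H)-one
Conditions: Ph3PCH3+ Br− (3 equiv), KN(SiMe3)2 (2.8 equiv), THF, 0 °C; then 13, −20 → 20 °C
Reagents that add atoms: methyltriphenylphosphonium bromide C[P+](c1ccccc1)(c1ccccc1)c1ccccc1.[Br-]
Why: Wittig methylenation of the ketone installs C14 and creates the exocyclic vinyl oxirane; the equatorial lactone C8–O bond of the rigid bicycle is poorly aligned for E1cB loss, and the extra ylide only deprotonates the primary alcohol reversibly.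

**Step 8**
Reactants: 14 (3aS,4S,5R,7aR)-4,5-epoxy-5-[(2S)-5-hydroxypentan-2-yl]-6-methylidenehexahydro-1-benzofuran-2(3H)-one
Product: 17 (3aS,4S,5R,7aR)-4,5-epoxy-5-[(2S)-5-hydroxypentan-2-yl]-3,6-dimethylidenehexahydro-1-benzofuran-2(3H)-one, via Mannich base 15 (not isolated), via ammonium iodide 16 (not isolated)
Conditions: LiN(iPr)2 (2.2 equiv), THF, −78 °C; CH2=NMe2+ I− (3 equiv), −78 → 0 °C; then MeI, MeOH, 20 °C; then aq. NaHCO3, CH2Cl2, 20 °C
Reagents that add atoms: N,N-dimethylmethyleneiminium iodide C=[N+](C)C.[I-]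
Why: Lactone enolate Mannich reaction with Eschenmoser's salt, N-methylation and Hofmann-type elimination give the α-methylene lactone, with the second equivalent of base holding the primary alcohol as its alkoxide; the enolate cannot open the oxirane because it sits on the same face as the C6–O bond.

**Step 9**
Reactants: 17 (3aS,4S,5R,7aR)-4,5-epoxy-5-[(2S)-5-hydroxypentan-2-yl]-3,6-dimethylidenehexahydro-1-benzofuran-2(3H)-one
Product: 18 (4S)-4-[(3aS,4S,5R,7aR)-4,5-epoxy-3,6-dimethylidene-2-oxooctahydro-1-benzofuran-5-yl]pentyl acetate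
Conditions: Ac2O, pyridine, DMAP (cat.), CH2Cl2, 0 °C
Reagents that add atoms: acetic anhydride CC(=O)OC(C)=O
Why: Standard DMAP-catalysed acetylation of the only free hydroxyl, placed here so that the acetate never meets the strong base of step 8.

**Step 10**
Reactants: 18 (4S)-4-[(3aS,4S,5R,7aR)-4,5-epoxy-3,6-dimethylidene-2-oxooctahydro-1-benzofuran-5-yl]pentyl acetate; 19 methacrylic acid
Product: 20 [(3aR,4S,7aR)-5-[(2S)-5-acetoxypentan-2-yl]-4-hydroxy-3-methylidene-2-oxo-2,3,3a,4,7,7a-hexahydro-1-benzofuran-6-yl]methyl 2-methylprop-2-enoate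
Conditions: 19 (1.5 equiv, present from the start), Pd(PPh3)4 (5 mol%), THF, 0 → 20 °C
Reagents that add atoms: none
Why: Tsuji–Trost-type 1,4-addition, in which zerovalent palladium ionises the vinyl oxirane to a π-allylpalladium alkoxide that is protonated at once by the acid (faster than attack of the alkoxide on the lactone), and methacrylate attacks the unhindered CH2 terminus C14, so the alkene moves into the tetrasubstituted C5=C10 position and the untouched C6–O bond appears as the free 6-OH with the configuration set in step 5.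

**Compound list**
1 | methyl (2E)-4,4-dimethoxybut-2-enoate | COC(OC)/C=C/C(=O)OC | starting material
2 | methyl (3S)-3-(dimethoxymethyl)pent-4-enoate | COC(OC)[C@H](C=C)CC(=O)OC | intermediate
3 | (3S)-3-(dimethoxymethyl)pent-4-enoic acid | COC(OC)[C@H](C=C)CC(=O)O | intermediate
4 | (S)-citronellal [(3S)-3,7-dimethyloct-6-enal] | C[C@@H](CCC=C(C)C)CC=O | starting material
5 | bromomagnesium (5S)-5,9-dimethyldeca-1,8-dien-3-olate (both C3 epimers) | C=CC(O[Mg]Br)C[C@@H](C)CCC=C(C)C | intermediate
6 | (5S)-5,9-dimethyldeca-1,8-dien-3-one | C=CC(=O)C[C@@H](C)CCC=C(C)C | intermediate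
7 | (3S,4E,8S)-3-(dimethoxymethyl)-8,12-dimethyl-6-oxotrideca-4,11-dienoic acid | COC(OC)[C@H](/C=C/C(=O)C[C@@H](C)CCC=C(C)C)CC(=O)O | intermediate
8 | (4S,5R)-4-(dimethoxymethyl)-5-[(4S)-4,8-dimethyl-2-oxonon-7-en-1-yl]oxolan-2-one (trans lactone) | O=C1C[C@H](C(OC)OC)[C@@H](CC(=O)C[C@@H](C)CCC=C(C)C)O1 | intermediate
9 | (2R,3S)-2-[(4S)-4,8-dimethyl-2-oxonon-7-en-1-yl]-5-oxooxolane-3-carbaldehyde | O=C1C[C@H](C=O)[C@@H](CC(=O)C[C@@H](C)CCC=C(C)C)O1 | intermediate
10 | (3aR,7aR)-5-[(2S)-6-methylhept-5-en-2-yl]-3a,7a-dihydro-1-benzofuran-2,6(3H,7H)-dione (trans-fused enone lactone) | O=C1C[C@H]2OC(=O)C[C@@H]2C=C1[C@@H](C)CCC=C(C)C | intermediate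
11 | (3aS,4S,5S,7aR)-4,5-epoxy-5-[(2S)-6-methylhept-5-en-2-yl]hexahydro-1-benzofuran-2,6-dione (oxirane cis to the C7–C11 bond) | O=C1C[C@H]2OC(=O)C[C@@H]2[C@@H]3O[C@@]31[C@@H](C)CCC=C(C)C | intermediate
12 | (3aS,4S,5S,7aR)-4,5-epoxy-5-[(2S)-5-oxopentan-2-yl]hexahydro-1-benzofuran-2,6-dione | O=C1C[C@H]2OC(=O)C[C@@H]2[C@@H]3O[C@@]31[C@@H](C)CCC=O | intermediate
13 | (3aS,4S,5S,7aR)-4,5-epoxy-5-[(2S)-5-hydroxypentan-2-yl]hexahydro-1-benzofuran-2,6-dione | O=C1C[C@H]2OC(=O)C[C@@H]2[C@@H]3O[C@@]31[C@@H](C)CCCO | intermediate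
14 | (3aS,4S,5R,7aR)-4,5-epoxy-5-[(2S)-5-hydroxypentan-2-yl]-6-methylidenehexahydro-1-benzofuran-2(3H)-one | C=C1C[C@H]2OC(=O)C[C@@H]2[C@@H]3O[C@@]31[C@@H](C)CCCO | intermediate
15 | 3-[(dimethylamino)methyl] derivative of 14 (both C3 epimers) | C=C1C[C@H]2OC(=O)C(CN(C)C)[C@@H]2[C@@H]3O[C@@]31[C@@H](C)CCCO | intermediate
16 | 3-[(trimethylammonio)methyl] derivative of 14, iodide (both C3 epimers) | C=C1C[C@H]2OC(=O)C(C[N+](C)(C)C)[C@@H]2[C@@H]3O[C@@]31[C@@H](C)CCCO.[I-] | intermediate
17 | (3aS,4S,5R,7aR)-4,5-epoxy-5-[(2S)-5-hydroxypentan-2-yl]-3,6-dimethylidenehexahydro-1-benzofuran-2(3H)-one | C=C1C[C@H]2OC(=O)C(=C)[C@@H]2[C@@H]3O[C@@]31[C@@H](C)CCCO | intermediate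
18 | (4S)-4-[(3aS,4S,5R,7aR)-4,5-epoxy-3,6-dimethylidene-2-oxooctahydro-1-benzofuran-5-yl]pentyl acetate | C=C1C[C@H]2OC(=O)C(=C)[C@@H]2[C@@H]3O[C@@]31[C@@H](C)CCCOC(C)=O | intermediate
19 | methacrylic acid | C=C(C)C(=O)O | starting material
20 | [(3aR,4S,7aR)-5-[(2S)-5-acetoxypentan-2-yl]-4-hydroxy-3-methylidene-2-oxo-2,3,3a,4,7,7a-hexahydro-1-benzofuran-6-yl]methyl 2-methylprop-2-enoate | C=C(C)C(=O)OCC1=C([C@@H](C)CCCOC(C)=O)[C@@H](O)[C@H]2C(=C)C(=O)O[C@@H]2C1 | target

**Step count and risks**
Total steps: 10. Longest linear sequence: 9 (steps 2–10 from (S)-citronellal; step 1 makes the second fragment).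

Steps most likely to fail:

Step 3, the proposed new tandem step. Risks are ring-closing metathesis of 6 onto its prenyl group, slow carboxylate addition and an incomplete trans preference. The fallback uses known chemistry only; it sets out from 6 and ester 2 (step 1 stopped before saponification) and comes back at 8. Cross-metathesis with the same ruthenium catalyst gives methyl (3S,4E,8S)-3-(dimethoxymethyl)-8,12-dimethyl-6-oxotrideca-4,11-dienoate F1. Copper-catalysed conjugate borylation (B2pin2, CuCl, NaOtBu, a Josiphos-type ligand chosen for the 4R sense, MeOH, THF) gives methyl (3S,4R,8S)-3-(dimethoxymethyl)-8,12-dimethyl-6-oxo-4-(4,4,5,5-tetramethyl-1,3,2-dioxaborolan-2-yl)tridec-11-enoate F2. Oxidation with NaBO3·4H2O, with retention at carbon, gives methyl (3S,4R,8S)-3-(dimethoxymethyl)-4-hydroxy-8,12-dimethyl-6-oxotridec-11-enoate F3, which lactonises to 8 with PPTS in warm toluene. The oxygen then arrives through a boron-for-oxygen relay instead of a carboxylate conjugate addition.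

Step 4. The free formyl lactone can epimerise at C7 and close to the cis-fused isomer, or lose the lactone by β-elimination and aromatise. The fallback sets out from 8 and comes back at 10 without ever liberating the aldehyde. TMSOTf and iPr2NEt in CH2Cl2 (−78 → 0 °C) form the ketone silyl enol ether and the oxocarbenium ion in situ, and an intramolecular Mukaiyama-type aldol cyclisation gives (3aS,7aR)-4-methoxy-5-[(2S)-6-methylhept-5-en-2-yl]hexahydro-1-benzofuran-2,6-dione F4 (mixture at C4 and C5). DBU in toluene then eliminates methanol to give 10.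

Step 5. The face selectivity rests on axial attack in the locked bicycle and could be low or reversed. The fallback sets out from 10 and comes back at 11 by hydroxyl-directed epoxidation. Reduction with a 2-methyl-CBS-oxazaborolidine and catecholborane at −78 °C (catalyst enantiomer chosen to deliver hydride syn to the C8–O bond) gives (3aR,6R,7aR)-6-hydroxy-5-[(2S)-6-methylhept-5-en-2-yl]-3a,6,7,7a-tetrahydro-1-benzofuran-2(3H)-one F5, whose hydroxyl is cis to the C7–C11 bond. VO(acac)2/tBuOOH epoxidises syn to that hydroxyl (the prenyl alkene is not touched) to give (3aS,4S,5R,6R,7aR)-4,5-epoxy-6-hydroxy-5-[(2S)-6-methylhept-5-en-2-yl]hexahydro-1-benzofuran-2(3H)-one F6. Dess–Martin periodinane returns the ketone 11.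

**Further compounds**
F1 | step 3 | methyl (3S,4E,8S)-3-(dimethoxymethyl)-8,12-dimethyl-6-oxotrideca-4,11-dienoate | COC(OC)[C@H](/C=C/C(=O)C[C@@H](C)CCC=C(C)C)CC(=O)OC
F2 | step 3 | methyl (3S,4R,8S)-3-(dimethoxymethyl)-8,12-dimethyl-6-oxo-4-(4,4,5,5-tetramethyl-1,3,2-dioxaborolan-2-yl)tridec-11-enoate | COC(OC)[C@H]([C@H](B1OC(C)(C)C(C)(C)O1)CC(=O)C[C@@H](C)CCC=C(C)C)CC(=O)OC
F3 | step 3 | methyl (3S,4R,8S)-3-(dimethoxymethyl)-4-hydroxy-8,12-dimethyl-6-oxotridec-11-enoate | COC(OC)[C@H]([C@H](O)CC(=O)C[C@@H](C)CCC=C(C)C)CC(=O)OC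
F4 | step 4 | (3aS,7aR)-4-methoxy-5-[(2S)-6-methylhept-5-en-2-yl]hexahydro-1-benzofuran-2,6-dione (mixture at C4 and C5) | O=C1C[C@H]2OC(=O)C[C@@H]2C(OC)C1[C@@H](C)CCC=C(C)C
F5 | step 5 | (3aR,6R,7aR)-6-hydroxy-5-[(2S)-6-methylhept-5-en-2-yl]-3a,6,7,7a-tetrahydro-1-benzofuran-2(3H)-one | O[C@@H]1C[C@H]2OC(=O)C[C@@H]2C=C1[C@@H](C)CCC=C(C)C
F6 | step 5 | (3aS,4S,5R,6R,7aR)-4,5-epoxy-6-hydroxy-5-[(2S)-6-methylhept-5-en-2-yl]hexahydro-1-benzofuran-2(3H)-one | O[C@@H]1C[C@H]2OC(=O)C[C@@H]2[C@@H]3O[C@@]31[C@@H](C)CCC=C(C)C
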